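The cyclohexane is numbered C1 (isopropylidene-bearing), C2, C3, C4 (CHMe), C5 (quaternary) and C6 (CH carrying the propanoic chain). One catalytic enantioselective Diels–Alder reaction forms C3–C4 and C5–C6 and sets C4, C5 and C6 together. The hidden feature is that the exocyclic C1=CMe2 alkene and the C6 acid chain are the two halves of a tertiary allylic seven-membered lactone. The diene is therefore a vinyl oxepinone, and the dienophile an (E)-2-(indolylmethyl)but-2-enal whose formyl group becomes the C5 methyl. Dissolving-metal opening of the lactone then reveals alkene, acid and free indole at once.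

Key step: step 7

Remark: the ring positions C1–C6 defined above are used for all intermediates; (Z)-2-bromobut-2-enal is prepared (step 5) and not assumed to be purchasable.

Step 1
Reactants: 1 2-methylbut-3-yn-2-ol; 2 pent-4-enoyl chloride
Product: 3 2-methylbut-3-yn-2-yl pent-4-enoate
Conditions: Et3N, DMAP (10 mol %), CH2Cl2, 0 °C to rt
Reagents that add atoms: none
Why: DMAP-catalysed acylation (nucleophilic acyl substitution) of the tertiary propargylic alcohol by the acid chloride; no stereocenter is formed.

Step 2
Reactants: 3 2-methylbut-3-yn-2-yl pent-4-enoate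
Product: 4 6-ethenyl-7,7-dimethyl-4,7-dihydrooxepin-2(3H)-one
Conditions: second-generation Grubbs catalyst (H2IMes)(PCy3)Cl2Ru=CHPh (5 mol %), ethylene (1 atm), CH2Cl2 (5 mM), 40 °C
Reagents that add atoms: none
Why: Ring-closing enyne metathesis in exo mode: the ruthenium alkylidene formed at the terminal alkene adds to the alkyne and the vinylcarbene is released as the 1-vinylcycloalkene, the gem-dimethyl group favouring the cisoid ester conformer; the ring fixes the C6 CH2 trans to the vinyl group, the outward geometry the diene needs in step 7.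

Step 3
Reactants: 5 3-methyl-1H-indole
Product: 6 3-methyl-1-(phenylsulfonyl)-1H-indole
Conditions: NaH, DMF, 0 °C; PhSO2Cl, 0 °C to rt
Reagents that add atoms: benzenesulfonyl chloride, O=S(=O)(Cl)c1ccccc1
Why: N-Sulfonylation of the sodium indolide; the group stabilises the later bromide and zinc reagent, silences the indole toward the acid catalyst of step 7 and leaves in step 9.

Step 4
Reactants: 6 3-methyl-1-(phenylsulfonyl)-1H-indole
Product: 7 3-(bromomethyl)-1-(phenylsulfonyl)-1H-indole
Conditions: NBS, (PhCO2)2 (5 mol %), PhCF3, 85 °C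
Reagents that add atoms: N-bromosuccinimide, O=C1CCC(=O)N1Br
Why: Wohl–Ziegler radical bromination at the indol-3-ylmethyl position; the N-phenylsulfonyl group suppresses ionic ring bromination and has no benzylic hydrogen of its own.

Step 5
Reactants: 8 (E)-but-2-enal
Product: 10 (Z)-2-bromobut-2-enal, via 2,3-dibromobutanal 9 (not isolated)
Conditions: Br2, CH2Cl2, 0 °C; then Et3N, 0 °C to rt
Reagents that add atoms: bromine, BrBr
Why: Anti addition of bromine to the alkene, then amine-induced dehydrobromination through the acidic α-hydrogen, should give the α-bromoenal as the more stable Z isomer (methyl trans to formyl).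

Step 6
Reactants: 7 3-(bromomethyl)-1-(phenylsulfonyl)-1H-indole; 10 (Z)-2-bromobut-2-enal
Product: 12 (E)-2-{[1-(phenylsulfonyl)-1H-indol-3-yl]methyl}but-2-enal, via benzylic zinc bromide 11 (not isolated)
Conditions: Zn dust, LiCl, THF, 0 °C; then added to 10, Pd(OAc)2 (2 mol %), SPhos (4 mol %), THF, 0 °C to rt
Reagents that add atoms: zinc, [Zn] (present only in intermediate 11)
Why: Negishi coupling: zinc insertion into the benzylic bromide gives 11, which couples under palladium catalysis with the alkenyl bromide with retention of alkene geometry, the organozinc tolerating the free aldehyde; the methyl group therefore stays trans to the formyl group (E).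

Step 7
Reactants: 4 6-ethenyl-7,7-dimethyl-4,7-dihydrooxepin-2(3H)-one; 12 (E)-2-{[1-(phenylsulfonyl)-1H-indol-3-yl]methyl}but-2-enal
Product: 13 (5aR,6S,7R)-1,1,7-trimethyl-3-oxo-6-{[1-(phenylsulfonyl)-1H-indol-3-yl]methyl}-1,3,4,5,5a,6,7,8-octahydro-2-benzoxepine-6-carbaldehyde (formyl cis to the lactone CH2 on C6 and trans to the C4 methyl)
Conditions: (S)-tetrahydro-1-(2-methylphenyl)-3,3-diphenyl-1H,3H-pyrrolo[1,2-c][1,3,2]oxazaborole (20 mol %), Tf2NH (17 mol %), CH2Cl2, −78 to −40 °C
Reagents that add atoms: none
Why: The triflimide-activated oxazaborolidinium binds the formyl oxygen of 12 (s-trans enal, formyl C–H···O contact, alkene stacked on a phenyl group), and the diene unit C3=C2–C1=C6 of 4 adds in a concerted, asynchronous [4+2] cycloaddition in which the C3–C4 bond leads and the C5–C6 bond follows. The closest known reaction type is the cationic oxazaborolidine-catalysed enantioselective Diels–Alder reaction of α-substituted enals such as 2-methylacrolein and tiglic aldehyde with acyclic and semicyclic dienes. The cyclohexene C1–C6 is closed in intermolecular [4+2] mode, suprafacial on both partners, fused to the lactone that is already in place. C4 follows from the E geometry of 12 (C4 methyl cis to the indolylmethyl group), C6 from the endo position of the small coordinated formyl group next to the outward ring CH2 of the diene (formyl cis to the C6 chain), and the absolute sense from the catalyst, whose (S) form is expected to leave the Re face of C5 open. The step needs ortho regioselectivity, which the alkyl-substituted C6 terminus and attack of the unhindered C3 terminus on the β-carbon C4 should secure, endo selectivity, which the bulky exo indolylmethyl group reinforces, and survival of the tertiary dienyl ester, for which the low temperature and the non-nucleophilic counter-ion are chosen.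

Step 8
Reactants: 13 the aldehyde of step 7
Product: 15 (5aS,6R,7R)-1,1,6,7-tetramethyl-6-{[1-(phenylsulfonyl)-1H-indol-3-yl]methyl}-4,5,5a,6,7,8-hexahydro-2-benzoxepin-3(1H)-one, via tosylhydrazone 14 (not isolated)
Conditions: TsNHNH2, THF, 4 Å MS, 50 °C; then catecholborane, 0 °C to rt; then NaOAc·3H2O, 65 °C
Reagents that add atoms: 4-methylbenzenesulfonohydrazide, Cc1ccc(S(=O)(=O)NN)cc1 (its atoms stay only in intermediate 14)
Why: Caglioti-type deoxygenation: condensation gives 14, catecholborane adds hydride to C=N and acetate triggers loss of sulfinate and N2 to leave the C5 methyl under near-neutral conditions that spare the tertiary allylic lactone; C5 has no α-hydrogen and keeps its configuration.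

Step 9
Reactants: 15 the lactone of step 8
Product: 16 suaveolindole, 3-[(1S,2R,3R)-2-(1H-indol-3-ylmethyl)-2,3-dimethyl-6-(propan-2-ylidene)cyclohexyl]propanoic acid
Conditions: Li, NH3(l), THF, −78 °C; NH4Cl; then aq. HCl to pH 3
Reagents that add atoms: none
Why: Dissolving-metal (Birch-type) reductive cleavage: electron transfer into the lactone expels the carboxylate from the tertiary allylic C–O bond, the C2–C1–CMe2 allyl anion should be protonated by ammonia at its less substituted terminus C2 to give the tetrasubstituted C1=CMe2 alkene, and the N–S bond is cleaved in the same flask; no stereocenter is touched and the indolide and carboxylate anions resist further reduction.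

Compound list
1 | 2-methylbut-3-yn-2-ol | CC(C)(O)C#C | starting material
2 | pent-4-enoyl chloride | C=CCCC(=O)Cl | starting material
3 | 2-methylbut-3-yn-2-yl pent-4-enoate | C=CCCC(=O)OC(C)(C)C#C | intermediate
4 | 6-ethenyl-7,7-dimethyl-4,7-dihydrooxepin-2(3H)-one | C=CC1=CCCC(=O)OC1(C)C | intermediate
5 | 3-methyl-1H-indole | Cc1c[nH]c2ccccc12 | starting material
6 | 3-methyl-1-(phenylsulfonyl)-1H-indole | Cc1cn(S(=O)(=O)c2ccccc2)c2ccccc12 | intermediate
7 | 3-(bromomethyl)-1-(phenylsulfonyl)-1H-indole | BrCc1cn(S(=O)(=O)c2ccccc2)c2ccccc12 | intermediate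
8 | (E)-but-2-enal | C/C=C/C=O | starting material
9 | (2R*,3S*)-2,3-dibromobutanal (racemic, one enantiomer drawn) | C[C@H](Br)[C@H](Br)C=O | intermediate
10 | (Z)-2-bromobut-2-enal | C/C=C(\Br)C=O | intermediate
11 | {[1-(phenylsulfonyl)-1H-indol-3-yl]methyl}zinc bromide | Br[Zn]Cc1cn(S(=O)(=O)c2ccccc2)c2ccccc12 | intermediate
12 | (E)-2-{[1-(phenylsulfonyl)-1H-indol-3-yl]methyl}but-2-enal | C/C=C(\Cc1cn(S(=O)(=O)c2ccccc2)c2ccccc12)C=O | intermediate
13 | (5aR,6S,7R)-1,1,7-trimethyl-3-oxo-6-{[1-(phenylsulfonyl)-1H-indol-3-yl]methyl}-1,3,4,5,5a,6,7,8-octahydro-2-benzoxepine-6-carbaldehyde | O=C[C@@]1(Cc2cn(S(=O)(=O)c3ccccc3)c3ccccc23)[C@H](C)CC=C2[C@H]1CCC(=O)OC2(C)C | intermediate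
14 | (E)-4-methylbenzenesulfonylhydrazone of 13, (5aS,6S,7R) | Cc1ccc(S(=O)(=O)N/N=C/[C@@]2(Cc3cn(S(=O)(=O)c4ccccc4)c4ccccc34)[C@H](C)CC=C3[C@H]2CCC(=O)OC3(C)C)cc1 | intermediate
15 | (5aS,6R,7R)-1,1,6,7-tetramethyl-6-{[1-(phenylsulfonyl)-1H-indol-3-yl]methyl}-4,5,5a,6,7,8-hexahydro-2-benzoxepin-3(1H)-one | C[C@@]1(Cc2cn(S(=O)(=O)c3ccccc3)c3ccccc23)[C@H](C)CC=C2[C@H]1CCC(=O)OC2(C)C | intermediate
16 | suaveolindole, 3-[(1S,2R,3R)-2-(1H-indol-3-ylmethyl)-2,3-dimethyl-6-(propan-2-ylidene)cyclohexyl]propanoic acid | CC(C)=C1CC[C@@H](C)[C@@](C)(Cc2c[nH]c3ccccc23)[C@@H]1CCC(=O)O | target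

Total step count: 9. Longest linear sequence: 6 steps (steps 3, 4, 6, 7, 8 and 9, from 5 to 16).

Steps most likely to fail

Step 7. The trisubstituted enal may be activated too weakly for bond formation at the congested C5–C6 site at temperatures at which the tertiary dienyl ester of 4 still resists acid-induced ionisation, and facial or endo control may erode. The fallback gives up catalyst control of the absolute configuration. It sets out from 4 and 12, which are combined with the achiral Lewis acid Me2AlCl (CH2Cl2, −78 to −20 °C). This should give the racemic endo adduct, that is 13 together with its mirror image, the (5aS,6R,7S)-configured aldehyde F1. Preparative chromatography on a chiral stationary phase then separates the two, and the route is rejoined at 13.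

Step 9. The allyl anion may be protonated at the CMe2 terminus, which would leave the double bond in the ring, or the indole nucleus may be partly reduced. The fallback replaces electron transfer by π-allyl chemistry and sets out from 15. With Pd(PPh3)4 (5 mol %) and NaBH4 in THF at rt, ionisation of the allylic lactone and hydride attack at the less hindered ring terminus C2 should give the N-protected acid, 3-[(1S,2R,3R)-2,3-dimethyl-2-{[1-(phenylsulfonyl)-1H-indol-3-yl]methyl}-6-(propan-2-ylidene)cyclohexyl]propanoic acid F2. Mg in MeOH at rt then removes the sulfonyl group, and the route is rejoined at 16.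

Step 2. The preferred transoid ester conformation may keep alkene and alkyne apart, so that oligomerisation and cross-metathesis with ethylene outrun closure of the seven-membered ring. The fallback builds the lactone by ring expansion instead of ring closure. It does not start from 3 but from commercial 2,2-dimethylcyclohexane-1,3-dione F3. KHMDS and PhNTf2 (THF, −78 °C) convert it into the mono-enol triflate, 6,6-dimethyl-5-oxocyclohex-1-en-1-yl trifluoromethanesulfonate F4. Baeyer–Villiger oxidation (mCPBA, NaHCO3, CH2Cl2, rt) with migration of the quaternary carbon should give the lactone 7,7-dimethyl-2-oxo-2,3,4,7-tetrahydrooxepin-6-yl trifluoromethanesulfonate F5, the electron-poor enol triflate resisting epoxidation. Stille coupling with tributyl(vinyl)stannane (Pd(PPh3)4, LiCl, THF, 65 °C) installs the vinyl group, and the route is rejoined at 4.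

Further compounds
F1 | step 7 | (5aS,6R,7S)-1,1,7-trimethyl-3-oxo-6-{[1-(phenylsulfonyl)-1H-indol-3-yl]methyl}-1,3,4,5,5a,6,7,8-octahydro-2-benzoxepine-6-carbaldehyde (enantiomer of 13) | O=C[C@]1(Cc2cn(S(=O)(=O)c3ccccc3)c3ccccc23)[C@@H](C)CC=C2[C@@H]1CCC(=O)OC2(C)C
F2 | step 9 | 3-[(1S,2R,3R)-2,3-dimethyl-2-{[1-(phenylsulfonyl)-1H-indol-3-yl]methyl}-6-(propan-2-ylidene)cyclohexyl]propanoic acid | CC(C)=C1CC[C@@H](C)[C@@](C)(Cc2cn(S(=O)(=O)c3ccccc3)c3ccccc23)[C@@H]1CCC(=O)O
F3 | step 2 | 2,2-dimethylcyclohexane-1,3-dione | CC1(C)C(=O)CCCC1=O
F4 | step 2 | 6,6-dimethyl-5-oxocyclohex-1-en-1-yl trifluoromethanesulfonate | CC1(C)C(=O)CCC=C1OS(=O)(=O)C(F)(F)F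
F5 | step 2 | 7,7-dimethyl-2-oxo-2,3,4,7-tetrahydrooxepin-6-yl trifluoromethanesulfonate | CC1(C)OC(=O)CCC=C1OS(=O)(=O)C(F)(F)F
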